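**Retrosynthetic overview**
1. Tetralin locants: C1 (CHAr), C2, C3, C4 (CH2), C4a, C5–C8, C8a; pendant ring C1′–C6′. The C1–C1′ bond and, in the same operation, the C1–C8a bond are disconnected, giving aryl Grignard reagent 11 and lactol 9, in which C1 is an aldehyde carbon masked in a temporary oxolane (O links C1 to the CH2 on C3).
2. Enabling feature: C1 lies between two aryl carbons that are each para to a phenol oxygen (C1′ para to the O on C4′; C8a para to the O on C6 of the benzo ring). The C1 carbinol therefore ionizes to a quinone-methide-type cation, and C8a is the nucleophilic carbon that closes ring C1–C2–C3–C4–C4a–C8a; every C1 isomer converges on 1,2-trans.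
3. Lactol 9 comes from trans lactone 7 (LiAlH4, acetal hydrolysis). C1 enters as CH(OMe)2 anti to the benzyl group of lactone 5 (sets C2), and the lactone C=O becomes the CH2OH on C2.
4. Lactone 5 comes from Stobbe condensation of 1 with 2, Rh-catalysed asymmetric hydrogenation (sets C3) and chemoselective ester reduction.
5. Ring order: both benzene rings are bought; a temporary γ-lactone, then the temporary oxolane (lactol), then the carbocycle last; hydrogenolysis of two benzyl ethers ends the route.

Key step: step 6

Remark: the target is taken as the (1S,2R,3R), all-trans isomer with OH on C6 and OMe on C7 of the tetralin (OH para to C8a), as the SMILES requires.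
Assumption: the antipode of the Rh/Et-DuPhos catalyst that gives (R)-4 is used; the sense of induction is taken over from related arylidene succinate half esters.

Step 1
Reactants: 1 3-(benzyloxy)-4-methoxybenzaldehyde; 2 dimethyl succinate
Product: 3 (E)-4-[3-(benzyloxy)-4-methoxyphenyl]-3-(methoxycarbonyl)but-3-enoic acid
Conditions: NaOMe, MeOH, reflux; then 2 M HCl
Reagents that add atoms: none
Why: Stobbe condensation, in which the succinate enolate adds to the aldehyde, the aldolate lactonizes onto the distal ester and E1cB opening of the paraconate should give the (E)-alkylidene half ester with the free acid on the CH2 arm, the regiochemistry that the later chemoselective reduction needs.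

Step 2
Reactants: 3 (E)-4-[3-(benzyloxy)-4-methoxyphenyl]-3-(methoxycarbonyl)but-3-enoic acid
Product: 4 (R)-4-[3-(benzyloxy)-4-methoxyphenyl]-3-(methoxycarbonyl)butanoic acid
Conditions: [Rh(cod)(Et-DuPhos)]BF4 (1 mol %), H2 (5 bar), MeOH, rt
Reagents that add atoms: none
Why: Rh/bisphosphine asymmetric hydrogenation of an itaconate-type half ester, in which chelation of the carboxylate and the ester to rhodium should direct hydrogen to one enantioface and set C3 as R under catalyst control, while the homogeneous catalyst leaves the benzyl ether intact.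

Step 3
Reactants: 4 (R)-4-[3-(benzyloxy)-4-methoxyphenyl]-3-(methoxycarbonyl)butanoic acid
Product: 5 (R)-4-[3-(benzyloxy)-4-methoxybenzyl]dihydrofuran-2(3H)-one
Conditions: KOH (1 equiv), EtOH, 0 °C; CaCl2, NaBH4, EtOH, −10 °C to rt; then 2 M HCl, rt
Reagents that add atoms: none
Why: chemoselective reduction of the ester beside the unreactive carboxylate by calcium borohydride formed in the flask, followed by acid lactonization of the γ-hydroxy acid, should give the β-benzyl lactone without touching the C3 stereocenter.

Step 4
Reactants: 5 (R)-4-[3-(benzyloxy)-4-methoxybenzyl]dihydrofuran-2(3H)-one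
Product: 7 (3S,4R)-4-[3-(benzyloxy)-4-methoxybenzyl]-3-(dimethoxymethyl)dihydrofuran-2(3H)-one, via silyl ketene acetal 6 (not isolated)
Conditions: LDA, THF, −78 °C; TMSCl, −78 to 0 °C; then HC(OMe)3, TMSOTf (10 mol %), CH2Cl2, −78 °C
Reagents that add atoms: trimethyl orthoformate COC(OC)OC
Why: Mukaiyama-type addition of the ketene silyl acetal to the dimethoxycarbenium ion from the orthoformate, in which the electrophile should approach the dihydrofuran face anti to the benzyl group and so set the new center (tetralin C2) trans, while the acetal holds C1 at the aldehyde level without an enolizable formyl lactone.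

Step 5
Reactants: 7 (3S,4R)-4-[3-(benzyloxy)-4-methoxybenzyl]-3-(dimethoxymethyl)dihydrofuran-2(3H)-one
Product: 9 (3R,4R)-4-[3-(benzyloxy)-4-methoxybenzyl]-3-(hydroxymethyl)tetrahydrofuran-2-ol (3,4-cis, both anomers), via diol acetal 8 (not isolated)
Conditions: LiAlH4, THF, 0 °C; Rochelle salt work-up; then 0.5 M HCl, THF–H2O, rt
Reagents that add atoms: water O
Why: hydride reduction of the lactone to the 1,4-diol followed by acid hydrolysis of the dimethyl acetal, in which the freed aldehyde should be captured by the CH2OH of the benzyl-bearing carbon as the five-membered lactol (the other CH2OH could only give a four-membered ring), so the 3,4-cis lactol follows from the configuration set in step 4 without new stereocontrol.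

Step 6
Reactants: 9 (3R,4R)-4-[3-(benzyloxy)-4-methoxybenzyl]-3-(hydroxymethyl)tetrahydrofuran-2-ol; 10 1-(benzyloxy)-4-bromo-2-methoxybenzene
Product: 14 [(1S,2R,3R)-6-(benzyloxy)-1-[4-(benzyloxy)-3-methoxyphenyl]-7-methoxy-1,2,3,4-tetrahydronaphthalene-2,3-diyl]dimethanol, via arylmagnesium bromide 11 (not isolated), via triol 12 (not isolated), via tetrahydrofuran ether 13 (not isolated)
Conditions: 10, Mg, THF, 40 °C; then 9, THF, 0 °C to rt (3.3 equiv of 11); then TFA, CH2Cl2, 0 °C to rt, same flask; K2CO3, MeOH work-up
Reagents that add atoms: none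
Why: Grignard reagent 11 adds to the open hydroxy aldehyde form of 9 and forms the C1–C1′ bond as a mixture of carbinol epimers 12; TFA then ionizes the C1–OH to a cation that the para oxygen on C4′ stabilizes as a quinone-methide-type oxocarbenium ion, which is captured reversibly by the oxygen of the CH2OH on C3 (oxolane 13) and irreversibly by C8a. The closest known reaction types are the addition of aryl Grignard reagents to lactols and the acid-mediated Friedel–Crafts cyclialkylation that converts 7-hydroxy and 7,9′-epoxy lignans into aryltetralins. The carbocycle C1–C2–C3–C4–C4a–C8a closes by 6-exo-trig attack of C8a on the C1=C1′ bond of the cation through a chair-like transition state, and the transient oxolane of 13 by 5-exo-trig attack of oxygen on the same carbon. C1 is the only new stereocenter: the planar cation erases the configuration of 12 and 13, and the C1′ aryl group takes the pseudo-equatorial position anti to the equatorial CH2OH on C2, so all isomers should funnel into the 1,2-trans-2,3-trans product, which is also the most stable one. The step needs three selectivities: the position on the pendant ring is fixed by the C–Mg bond para to OBn, closure at C8a and not at the hindered ring carbon between CH2 and OBn is secured by the para benzyloxy group, and ring closure over intermolecular arylation by the arene formed on quenching excess 11 is secured by the six-membered transition state.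

Step 7
Reactants: 14 [(1S,2R,3R)-6-(benzyloxy)-1-[4-(benzyloxy)-3-methoxyphenyl]-7-methoxy-1,2,3,4-tetrahydronaphthalene-2,3-diyl]dimethanol
Product: 15 [(1S,2R,3R)-6-hydroxy-1-(4-hydroxy-3-methoxyphenyl)-7-methoxy-1,2,3,4-tetrahydronaphthalene-2,3-diyl]dimethanol
Conditions: H2 (1 atm), 10% Pd/C, EtOAc–MeOH, rt
Reagents that add atoms: none
Why: catalytic hydrogenolysis of the two aryl benzyl ethers, which should leave the primary alcohols, the methyl ethers and the C–C bonds of the C1 diarylmethine untouched, so that no stereocenter is affected.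

**Compound list**
1 | 3-(benzyloxy)-4-methoxybenzaldehyde | COc1ccc(C=O)cc1OCc1ccccc1 | starting material
2 | dimethyl succinate | COC(=O)CCC(=O)OC | starting material
3 | (E)-4-[3-(benzyloxy)-4-methoxyphenyl]-3-(methoxycarbonyl)but-3-enoic acid | COC(=O)/C(CC(=O)O)=C/c1ccc(OC)c(OCc2ccccc2)c1 | intermediate
4 | (R)-4-[3-(benzyloxy)-4-methoxyphenyl]-3-(methoxycarbonyl)butanoic acid | OC(=O)C[C@@H](Cc1ccc(OC)c(OCc2ccccc2)c1)C(=O)OC | intermediate
5 | (R)-4-[3-(benzyloxy)-4-methoxybenzyl]dihydrofuran-2(3H)-one | O=C1C[C@@H](Cc2ccc(OC)c(OCc3ccccc3)c2)CO1 | intermediate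
6 | (R)-[[4-[3-(benzyloxy)-4-methoxybenzyl]-4,5-dihydrofuran-2-yl]oxy]trimethylsilane | C[Si](C)(C)OC1=C[C@@H](Cc2ccc(OC)c(OCc3ccccc3)c2)CO1 | intermediate
7 | (3S,4R)-4-[3-(benzyloxy)-4-methoxybenzyl]-3-(dimethoxymethyl)dihydrofuran-2(3H)-one (3,4-trans) | O=C1[C@H](C(OC)OC)[C@@H](Cc2ccc(OC)c(OCc3ccccc3)c2)CO1 | intermediate
8 | (2R,3R)-2-[3-(benzyloxy)-4-methoxybenzyl]-3-(dimethoxymethyl)butane-1,4-diol | OC[C@H](C(OC)OC)[C@@H](Cc1ccc(OC)c(OCc2ccccc2)c1)CO | intermediate
9 | (3R,4R)-4-[3-(benzyloxy)-4-methoxybenzyl]-3-(hydroxymethyl)tetrahydrofuran-2-ol (3,4-cis, both anomers) | OC1OC[C@H](Cc2ccc(OC)c(OCc3ccccc3)c2)[C@@H]1CO | intermediate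
10 | 1-(benzyloxy)-4-bromo-2-methoxybenzene | COc1cc(Br)ccc1OCc1ccccc1 | starting material
11 | [4-(benzyloxy)-3-methoxyphenyl]magnesium bromide | COc1cc([Mg]Br)ccc1OCc1ccccc1 | intermediate
12 | (1RS,2R,3R)-1-[4-(benzyloxy)-3-methoxyphenyl]-3-[3-(benzyloxy)-4-methoxybenzyl]-2-(hydroxymethyl)butane-1,4-diol | OC(c1ccc(OCc2ccccc2)c(OC)c1)[C@@H](CO)[C@H](CO)Cc1ccc(OC)c(OCc2ccccc2)c1 | intermediate
13 | [(3R,4R)-2-[4-(benzyloxy)-3-methoxyphenyl]-4-[3-(benzyloxy)-4-methoxybenzyl]tetrahydrofuran-3-yl]methanol (both C2 epimers) | OC[C@@H]1C(c2ccc(OCc3ccccc3)c(OC)c2)OC[C@@H]1Cc1ccc(OC)c(OCc2ccccc2)c1 | intermediate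
14 | [(1S,2R,3R)-6-(benzyloxy)-1-[4-(benzyloxy)-3-methoxyphenyl]-7-methoxy-1,2,3,4-tetrahydronaphthalene-2,3-diyl]dimethanol | COc1cc([C@H]2c3cc(OC)c(OCc4ccccc4)cc3C[C@@H](CO)[C@@H]2CO)ccc1OCc1ccccc1 | intermediate
15 | [(1S,2R,3R)-6-hydroxy-1-(4-hydroxy-3-methoxyphenyl)-7-methoxy-1,2,3,4-tetrahydronaphthalene-2,3-diyl]dimethanol | COc1cc([C@H]2c3cc(OC)c(O)cc3C[C@@H](CO)[C@@H]2CO)ccc1O | target

Total step count: 7. Longest linear sequence: 7 steps (1 to 15); bromide 10 enters in step 6.

**Steps most likely to fail**

Step 6. The Grignard reagent may act as a base on the open hydroxy aldehyde (enolization with loss of the C2 configuration, or retro-aldol loss of the CH2OH arm) instead of adding to it. In the acid phase the cation may also be intercepted by the arene left from the quench before ring closure. The fallback makes the C1–C1′ bond at the oxocarbenium level and separates the two events. It sets out from 9, which is condensed with benzenesulfinic acid (CaCl2, CH2Cl2) to the anomeric sulfone [(3R,4R)-4-[3-(benzyloxy)-4-methoxybenzyl]-2-(phenylsulfonyl)tetrahydrofuran-3-yl]methanol F1. The arylzinc reagent [4-(benzyloxy)-3-methoxyphenyl]zinc bromide F2, made from 11 and ZnBr2 in THF, then displaces the sulfinate through the cyclic oxocarbenium ion to give oxolane 13, which is isolated this time. Treatment of purified 13 with TFA in CH2Cl2 opens the benzylic ether and closes the carbocycle, and the route is rejoined at 14.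

Step 4. The ketene acetal may add to the dialkoxycarbenium ion with insufficient facial discrimination, or the β-alkoxy acetal may lose methanol to the methoxymethylene lactone under the Lewis acid, which would erase the C2 center. The fallback brings C1 in as a thioacetal, which cannot eliminate. It sets out from 5: ketene acetal 6 is treated with 1,3-dithienium tetrafluoroborate (CH2Cl2, −78 °C) to give (3R,4R)-4-[3-(benzyloxy)-4-methoxybenzyl]-3-(1,3-dithian-2-yl)dihydrofuran-2(3H)-one F3. LiAlH4 reduces it to (2R,3R)-2-[3-(benzyloxy)-4-methoxybenzyl]-3-(1,3-dithian-2-yl)butane-1,4-diol F4. Buffered alkylative hydrolysis (MeI, CaCO3, MeCN–H2O) frees the aldehyde, which closes to the lactol, so the route is rejoined at 9. This path also avoids the acidic unmasking of step 5.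

Step 3. The borohydride may fail to discriminate between ester and carboxylate (over- or under-reduction), or lactonization may stall at the hydroxy acid. The fallback gives up chemoselective reduction for regioselective oxidation. It sets out from 4, which LiAlH4 reduces at both carbonyl groups to (R)-2-[3-(benzyloxy)-4-methoxybenzyl]butane-1,4-diol F5. Ruthenium-catalysed transfer dehydrogenation (RuH2(PPh3)4, benzalacetone, toluene) then oxidizes the less hindered primary alcohol first and lactonizes through the lactol, so the route is rejoined at 5.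

Further compounds
F1 | step 6 | [(3R,4R)-4-[3-(benzyloxy)-4-methoxybenzyl]-2-(phenylsulfonyl)tetrahydrofuran-3-yl]methanol | O=S(=O)(c1ccccc1)C1OC[C@H](Cc2ccc(OC)c(OCc3ccccc3)c2)[C@@H]1CO
F2 | step 6 | [4-(benzyloxy)-3-methoxyphenyl]zinc bromide | COc1cc([Zn]Br)ccc1OCc1ccccc1
F3 | step 4 | (3R,4R)-4-[3-(benzyloxy)-4-methoxybenzyl]-3-(1,3-dithian-2-yl)dihydrofuran-2(3H)-one | O=C1[C@H](C2SCCCS2)[C@@H](Cc2ccc(OC)c(OCc3ccccc3)c2)CO1
F4 | step 4 | (2R,3R)-2-[3-(benzyloxy)-4-methoxybenzyl]-3-(1,3-dithian-2-yl)butane-1,4-diol | OC[C@H](C1SCCCS1)[C@@H](Cc1ccc(OC)c(OCc2ccccc2)c1)CO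
F5 | step 3 | (R)-2-[3-(benzyloxy)-4-methoxybenzyl]butane-1,4-diol | OCC[C@@H](Cc1ccc(OC)c(OCc2ccccc2)c1)CO
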